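**Plan**

1. Numbering used in the discussion: ring A = C1 (chain), C3–OH, C4–OH, C5 (biaryl carbon). Ring B = C1' (biaryl carbon), C3'–OH, C4'–OH, C6' (chain). Each chain is (CH2)8–C(=O)–(2,6-dihydroxyphenyl).
2. Cuts, in retrosynthetic order: the four O–CH3 masks on the two resorcinol rings, the C3–O and C3'–O bonds, in each chain the bond between the benzylic carbon and its neighbour (as an alkene), the C5–C1' biaryl bond, and the carbonyl–aryl bond of each ketone.
3. Feature that allows the key step: the C4 hydroxyl of ring A lies para to the chain and has C5 blocked by ring B. The C4' hydroxyl of ring B lies para to the biaryl bond and has C5' flanked by the C6' chain. In each ring the one open, uncrowded ortho carbon (C3, C3') is therefore where the second catechol oxygen belongs.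
4. Forward: no ring is built, since all four benzene rings are bought. A C8 keto-phosphonium arm and a dibenzyloxy biaryl dialdehyde are made separately and joined by a double Wittig reaction. Hydrogenation then saturates the alkenes and frees the phenols, both rings are oxygenated at once, and the methyl ethers are cleaved last.
5. Stereochemistry: none to set. The target has no stereocentre, the biaryl axis carries only two ortho substituents, and the alkene geometry from the Wittig step vanishes on hydrogenation.

Key step: step 10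

Remark: compound names use biphenyl locants (biaryl carbons 1 and 1'), while the discussion keeps the ring A/ring B numbering of the plan. The Wittig product is written without alkene geometry because both isomers converge on hydrogenation, and the biaryl axis is taken as freely rotating, so the target is treated as achiral.

**Step 1**
Reactants: 1 8-bromooctanoic acid
Product: 3 8-bromo-N-methoxy-N-methyloctanamide, via acyl imidazolide 2 (not isolated)
Conditions: CDI (1.1 equiv), CH2Cl2, rt; then MeNH(OMe)·HCl (1.2 equiv), rt
Reagents that add atoms: N,O-dimethylhydroxylamine hydrochloride, CNOC.Cl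
Why: Activation of the acid as its acyl imidazolide followed by aminolysis is a standard Weinreb amide synthesis, and the near-neutral medium at room temperature leaves the primary bromide alone.

**Step 2**
Reactants: 3 8-bromo-N-methoxy-N-methyloctanamide; 4 1,3-dimethoxybenzene
Product: 7 8-bromo-1-(2,6-dimethoxyphenyl)octan-1-one, via 2,6-dimethoxyphenyllithium 5 (not isolated), via lithium hemiaminal adduct 6 (not isolated)
Conditions: 4, n-BuLi (1.0 equiv), THF, 0 °C to rt; then 3, −78 to −20 °C; 1 M HCl
Reagents that add atoms: none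
Why: Directed ortho-metalation occurs at the carbon between the two methoxy groups and the Weinreb ketone synthesis halts at chelated adduct 6 until the acid quench, while the crowded aryllithium, used without excess and kept at or below −20 °C, should displace the primary bromide far more slowly than it adds to the amide.

**Step 3**
Reactants: 7 8-bromo-1-(2,6-dimethoxyphenyl)octan-1-one
Product: 8 [8-(2,6-dimethoxyphenyl)-8-oxooctyl]triphenylphosphonium bromide
Conditions: PPh3 (1.1 equiv), MeCN, reflux
Reagents that add atoms: triphenylphosphine, c1ccc(cc1)P(c1ccccc1)c1ccccc1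
Why: This is an SN2 quaternisation of triphenylphosphine by a primary alkyl bromide, to which the shielded ketone and the aryl ethers are inert.

**Step 4**
Reactants: 9 3-bromo-4-hydroxybenzaldehyde
Product: 10 4-(benzyloxy)-3-bromobenzaldehyde
Conditions: BnBr, K2CO3, DMF, rt
Reagents that add atoms: benzyl bromide, BrCc1ccccc1
Why: Williamson ether synthesis on an acidic para-formyl phenol, with benzyl chosen because the later hydrogenation removes it at no cost in steps.

**Step 5**
Reactants: 10 4-(benzyloxy)-3-bromobenzaldehyde
Product: 11 4-(benzyloxy)-3-(4,4,5,5-tetramethyl-1,3,2-dioxaborolan-2-yl)benzaldehyde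
Conditions: B2pin2, Pd(dppf)Cl2 (3 mol %), KOAc, 1,4-dioxane, 90 °C
Reagents that add atoms: bis(pinacolato)diboron, CC1(C)OB(OC1(C)C)B1OC(C)(C)C(C)(C)O1
Why: Miyaura borylation tolerates aldehydes and benzyl ethers, and boron is placed on the ring A half because the alternative boronate with an ortho formyl group would be prone to protodeboronation.

**Step 6**
Reactants: 12 2-bromo-5-hydroxybenzaldehyde
Product: 13 5-(benzyloxy)-2-bromobenzaldehyde
Conditions: BnBr, K2CO3, DMF, rt
Reagents that add atoms: benzyl bromide, BrCc1ccccc1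
Why: Williamson ether synthesis under mild carbonate conditions that touch neither the aryl bromide nor the aldehyde.

**Step 7**
Reactants: 11 4-(benzyloxy)-3-(4,4,5,5-tetramethyl-1,3,2-dioxaborolan-2-yl)benzaldehyde; 13 5-(benzyloxy)-2-bromobenzaldehyde
Product: 14 2,4'-bis(benzyloxy)biphenyl-5,2'-dicarbaldehyde
Conditions: Pd(OAc)2 (2 mol %), SPhos (4 mol %), K3PO4, toluene/H2O, 80 °C
Reagents that add atoms: none
Why: Suzuki–Miyaura coupling forms the C5–C1' bond, the ortho formyl group speeding oxidative addition of 13 to zerovalent palladium and the bulky electron-rich biarylphosphine coping with one ortho substituent on each partner.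

**Step 8**
Reactants: 8 [8-(2,6-dimethoxyphenyl)-8-oxooctyl]triphenylphosphonium bromide; 14 2,4'-bis(benzyloxy)biphenyl-5,2'-dicarbaldehyde
Product: 16 9,9'-[2,4'-bis(benzyloxy)biphenyl-5,2'-diyl]bis[1-(2,6-dimethoxyphenyl)non-8-en-1-one] (mixture of alkene isomers), via keto ylide 15 (not isolated)
Conditions: 8 (2.4 equiv), NaN(SiMe3)2 (2.3 equiv), THF, −20 °C; then 14, −78 °C to rt
Reagents that add atoms: none
Why: In this Wittig olefination of aromatic aldehydes with a non-stabilised ylide, the CH2 next to phosphorus is several pKa units more acidic than the CH2 next to the twisted aryl ketone, the base is kept just short of the salt, the di-ortho-substituted carbonyl is too shielded for ylide attack and an eight-membered closure is disfavoured, so both formyl groups should be olefinated.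

**Step 9**
Reactants: 16 9,9'-[2,4'-bis(benzyloxy)biphenyl-5,2'-diyl]bis[1-(2,6-dimethoxyphenyl)non-8-en-1-one]
Product: 17 9,9'-(2,4'-dihydroxybiphenyl-5,2'-diyl)bis[1-(2,6-dimethoxyphenyl)nonan-1-one]
Conditions: H2 (1 atm), 10% Pd/C, EtOAc/EtOH, rt
Reagents that add atoms: none
Why: Catalytic hydrogenation saturates both styrene-type alkenes and hydrogenolyses both benzyl ethers in one operation, while the twisted di-ortho-substituted aryl ketones should be reduced only sluggishly under one atmosphere in neutral solvent.

**Step 10**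
Reactants: 17 9,9'-(2,4'-dihydroxybiphenyl-5,2'-diyl)bis[1-(2,6-dimethoxyphenyl)nonan-1-one]
Product: 19 9,9'-(2,3,4',5'-tetrahydroxybiphenyl-5,2'-diyl)bis[1-(2,6-dimethoxyphenyl)nonan-1-one], via bis-ortho-quinone 18 (not isolated)
Conditions: IBX (2.3 equiv), DMF, 0 °C to rt, dark, Ar; then Na2S2O4, H2O, 0 °C to rt
Reagents that add atoms: 2-iodoxybenzoic acid (IBX), O=C1OI(=O)(O)c2ccccc12
Why: Each phenol oxygen displaces the hydroxyl ligand on pentavalent iodine, the aryloxy iodane hands one oxo oxygen to the adjacent ring carbon in an intramolecular shift while iodine falls to the trivalent state, and the catechol-bound trivalent iodine then collapses to 2-iodobenzoic acid (monovalent iodine) and the ortho-quinone, so one equivalent of IBX serves each ring and Na2S2O4 finally reduces 18 to 19. The closest known reaction type is the IBX ortho-oxygenation of electron-rich 4-alkylphenols to 4-alkylcatechols with reductive work-up, applied here to two phenols of one molecule. On ring A the oxygen must go to the C3–H carbon, and it should, because the other ortho carbon C5 is quaternary and shielded by the twisted ring B, which disfavours ipso delivery to an ortho-quinol. On ring B the needed selectivity is C3' over C5', and the substrate secures it through the C6' chain, which is pushed toward C5' by the neighbouring ring A and crowds that carbon against the bulky iodane, whereas C3' has only the C2' hydrogen beside it. Para-quinones are excluded since C1 and C1' are substituted, the aryl methyl ethers lack the free hydroxyl that IBX needs, ketone dehydrogenation and benzylic oxidation by IBX call for heating, and prompt reduction forestalls tautomerisation of 18 to quinone methides or addition of a still unoxidised hydroxyl to a quinone ring. No ring closes and no stereocentre forms.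

**Step 11**
Reactants: 19 9,9'-(2,3,4',5'-tetrahydroxybiphenyl-5,2'-diyl)bis[1-(2,6-dimethoxyphenyl)nonan-1-one]
Product: 20 9,9'-(2,3,4',5'-tetrahydroxybiphenyl-5,2'-diyl)bis[1-(2,6-dihydroxyphenyl)nonan-1-one] (target)
Conditions: BBr3 (12 equiv), CH2Cl2, −78 °C to rt, Ar; then H2O, 0 °C
Reagents that add atoms: none
Why: In this Lewis-acid aryl methyl ether cleavage BBr3 binds each methoxy oxygen, helped by chelation to the neighbouring carbonyl, and bromide removes the methyl group by SN2, the catechols being held as cyclic borates until hydrolysis, which is the usual unmasking of 2,6-dimethoxyphenyl ketones.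

**Compound list**

1 | 8-bromooctanoic acid | OC(=O)CCCCCCCBr | starting material
2 | 8-bromo-1-(1H-imidazol-1-yl)octan-1-one (acyl imidazolide, formed in situ) | O=C(CCCCCCCBr)n1ccnc1 | intermediate
3 | 8-bromo-N-methoxy-N-methyloctanamide | CON(C)C(=O)CCCCCCCBr | intermediate
4 | 1,3-dimethoxybenzene | COc1cccc(OC)c1 | starting material
5 | 2,6-dimethoxyphenyllithium (formed in situ) | [Li]c1c(OC)cccc1OC | intermediate
6 | lithium 8-bromo-1-(2,6-dimethoxyphenyl)-1-[methoxy(methyl)amino]octan-1-olate (racemic, formed in situ) | [Li+].[O-]C(CCCCCCCBr)(N(C)OC)c1c(OC)cccc1OC | intermediate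
7 | 8-bromo-1-(2,6-dimethoxyphenyl)octan-1-one | O=C(CCCCCCCBr)c1c(OC)cccc1OC | intermediate
8 | [8-(2,6-dimethoxyphenyl)-8-oxooctyl]triphenylphosphonium bromide | [Br-].O=C(CCCCCCC[P+](c1ccccc1)(c1ccccc1)c1ccccc1)c1c(OC)cccc1OC | intermediate
9 | 3-bromo-4-hydroxybenzaldehyde | O=Cc1ccc(O)c(Br)c1 | starting material
10 | 4-(benzyloxy)-3-bromobenzaldehyde | O=Cc1ccc(OCc2ccccc2)c(Br)c1 | intermediate
11 | 4-(benzyloxy)-3-(4,4,5,5-tetramethyl-1,3,2-dioxaborolan-2-yl)benzaldehyde | O=Cc1ccc(OCc2ccccc2)c(B2OC(C)(C)C(C)(C)O2)c1 | intermediate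
12 | 2-bromo-5-hydroxybenzaldehyde | O=Cc1cc(O)ccc1Br | starting material
13 | 5-(benzyloxy)-2-bromobenzaldehyde | O=Cc1cc(OCc2ccccc2)ccc1Br | intermediate
14 | 2,4'-bis(benzyloxy)biphenyl-5,2'-dicarbaldehyde | O=Cc1ccc(OCc2ccccc2)c(-c2ccc(OCc3ccccc3)cc2C=O)c1 | intermediate
15 | 1-(2,6-dimethoxyphenyl)-8-(triphenyl-λ5-phosphanylidene)octan-1-one (keto ylide, formed in situ) | O=C(CCCCCCC=P(c1ccccc1)(c1ccccc1)c1ccccc1)c1c(OC)cccc1OC | intermediate
16 | 9,9'-[2,4'-bis(benzyloxy)biphenyl-5,2'-diyl]bis[1-(2,6-dimethoxyphenyl)non-8-en-1-one] (alkene isomers, geometry not specified) | O=C(CCCCCCC=Cc1ccc(OCc2ccccc2)c(-c2ccc(OCc3ccccc3)cc2C=CCCCCCCC(=O)c2c(OC)cccc2OC)c1)c1c(OC)cccc1OC | intermediate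
17 | 9,9'-(2,4'-dihydroxybiphenyl-5,2'-diyl)bis[1-(2,6-dimethoxyphenyl)nonan-1-one] | O=C(CCCCCCCCc1ccc(O)c(-c2ccc(O)cc2CCCCCCCCC(=O)c2c(OC)cccc2OC)c1)c1c(OC)cccc1OC | intermediate
18 | 5-[9-(2,6-dimethoxyphenyl)-9-oxononyl]-3-{6-[9-(2,6-dimethoxyphenyl)-9-oxononyl]-3,4-dioxocyclohexa-1,5-dien-1-yl}cyclohexa-3,5-diene-1,2-dione (bis-ortho-quinone, formed in situ) | O=C(CCCCCCCCC1=CC(=O)C(=O)C(C2=CC(=O)C(=O)C=C2CCCCCCCCC(=O)c2c(OC)cccc2OC)=C1)c1c(OC)cccc1OC | intermediate
19 | 9,9'-(2,3,4',5'-tetrahydroxybiphenyl-5,2'-diyl)bis[1-(2,6-dimethoxyphenyl)nonan-1-one] | O=C(CCCCCCCCc1cc(O)c(O)c(-c2cc(O)c(O)cc2CCCCCCCCC(=O)c2c(OC)cccc2OC)c1)c1c(OC)cccc1OC | intermediate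
20 | 9,9'-(2,3,4',5'-tetrahydroxybiphenyl-5,2'-diyl)bis[1-(2,6-dihydroxyphenyl)nonan-1-one] | O=C(CCCCCCCCc1cc(O)c(O)c(-c2cc(O)c(O)cc2CCCCCCCCC(=O)c2c(O)cccc2O)c1)c1c(O)cccc1O | target

**Step count**

Total step count: 11.
Longest linear sequence: 7 steps (steps 4, 5, 7, 8, 9, 10, 11). The arm sequence, steps 1, 2, 3, 8, 9, 10, 11, is equally long.

**Steps most likely to fail**

**Step 10.** Several things may go wrong:
- Oxygen delivery on ring B may not discriminate well enough between C3' and the chain-flanked C5'.
- Ipso oxygenation at C5 may intrude.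
- The quinone stage may decay by tautomerisation.
- A ring A hydroxyl may add to an already oxidised ring B if the two rings react at different rates.

The fallback sets out from 17 and comes back at 19 without passing through a quinone. Both phenols would be ortho-formylated through their magnesium phenoxides (MgCl2, Et3N, paraformaldehyde, MeCN, reflux; Casnati–Skattebøl formylation). This reaction is markedly more sensitive to a flanking alkyl group, and it should give 9,9'-(3,5'-diformyl-2,4'-dihydroxybiphenyl-5,2'-diyl)bis[1-(2,6-dimethoxyphenyl)nonan-1-one] F1. A double Dakin oxidation (H2O2, NaOH, THF/H2O, 0 °C) would then exchange both formyl groups for hydroxyl groups and deliver 19. The hindered, non-phenolic ketones stay outside the reach of the peroxide.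

**Step 8.** Proton shuffling from the ketone α-CH2 to the ylide may be followed by aldol attack of the enolate on the formyl groups. Olefination may also stop after only one of the two aldehydes has reacted.

The fallback sets out from 14 (with 1 as chain source) and comes back at 16, introducing the ketones only after the olefination.
- Acid 1 and PPh3 in MeCN at reflux would give (7-carboxyheptyl)triphenylphosphonium bromide F2.
- Two equivalents of NaN(SiMe3)2 per salt in THF would turn it into sodium 8-(triphenyl-λ5-phosphanylidene)octanoate F3.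
- This ylide would olefinate 14 to 9,9'-[2,4'-bis(benzyloxy)biphenyl-5,2'-diyl]bis(non-8-enoic acid) F4.
- Coupling with MeNH(OMe)·HCl (EDC·HCl, Et3N, CH2Cl2) would give the bis-Weinreb amide 9,9'-[2,4'-bis(benzyloxy)biphenyl-5,2'-diyl]bis(N-methoxy-N-methylnon-8-enamide) F5.
- Addition of aryllithium 5 (THF, −78 to 0 °C) would pass through the double lithium hemiaminal adduct F6 and release 16 on acid quench.

**Step 2.** Addition of the crowded aryllithium to the amide may be sluggish. That would let α-deprotonation, base-induced loss of formaldehyde from the N-methoxy group or displacement of the bromide compete.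

The fallback sets out from 3 and comes back at 7, working one oxidation level lower. i-Bu2AlH (THF, −78 °C) would reduce 3 to 8-bromooctanal F7, to which 5 adds rapidly at −78 °C to give racemic 8-bromo-1-(2,6-dimethoxyphenyl)octan-1-ol F8. Dess–Martin periodinane (CH2Cl2, rt) would then oxidise the carbinol to 7.

**Further compounds**

F1 | step 10 | 9,9'-(3,5'-diformyl-2,4'-dihydroxybiphenyl-5,2'-diyl)bis[1-(2,6-dimethoxyphenyl)nonan-1-one] | O=C(CCCCCCCCc1cc(C=O)c(O)c(-c2cc(C=O)c(O)cc2CCCCCCCCC(=O)c2c(OC)cccc2OC)c1)c1c(OC)cccc1OC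
F2 | step 8 | (7-carboxyheptyl)triphenylphosphonium bromide | [Br-].OC(=O)CCCCCCC[P+](c1ccccc1)(c1ccccc1)c1ccccc1
F3 | step 8 | sodium 8-(triphenyl-λ5-phosphanylidene)octanoate | [Na+].[O-]C(=O)CCCCCCC=P(c1ccccc1)(c1ccccc1)c1ccccc1
F4 | step 8 | 9,9'-[2,4'-bis(benzyloxy)biphenyl-5,2'-diyl]bis(non-8-enoic acid) (alkene isomers) | OC(=O)CCCCCCC=Cc1ccc(OCc2ccccc2)c(-c2ccc(OCc3ccccc3)cc2C=CCCCCCCC(O)=O)c1
F5 | step 8 | 9,9'-[2,4'-bis(benzyloxy)biphenyl-5,2'-diyl]bis(N-methoxy-N-methylnon-8-enamide) (alkene isomers) | CON(C)C(=O)CCCCCCC=Cc1ccc(OCc2ccccc2)c(-c2ccc(OCc3ccccc3)cc2C=CCCCCCCC(=O)N(C)OC)c1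
F6 | step 8 | dilithium double hemiaminal adduct of F5 with 5 | [Li+].[Li+].[O-]C(CCCCCCC=Cc1ccc(OCc2ccccc2)c(-c2ccc(OCc3ccccc3)cc2C=CCCCCCCC([O-])(N(C)OC)c2c(OC)cccc2OC)c1)(N(C)OC)c1c(OC)cccc1OC
F7 | step 2 | 8-bromooctanal | O=CCCCCCCCBr
F8 | step 2 | 8-bromo-1-(2,6-dimethoxyphenyl)octan-1-ol (racemic) | OC(CCCCCCCBr)c1c(OC)cccc1OC
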